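**Retrosynthetic overview**

1. The target (11) ⇐ tetramethyl ether 10 by global O-demethylation.
2. 10 ⇐ acyclic diketo ester 7 in one pot: C1–C8 first (Dieckmann-type acylation, cyclopentanone), then C4–C5 and C3=C4 (aldol condensation, bridging cyclohexenone).
3. 7 ⇐ keto ester 5 + 4-methoxycinnamoyl chloride 6 (Claisen C-acylation of the methyl ketone).
4. 5 ⇐ enal 3 + enone 4 + methanol: chiral-carbene homoenolate Michael addition makes C6–C7 and both benzylic stereocentres.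
5. 3 ⇐ 3,5-dimethoxybenzaldehyde 1 (Wittig homologation).

Locants: C1–C8 are those of the bicyclo[3.2.1]oct-3-ene-2,8-dione core of the target and are carried back onto every intermediate. Read from the SMILES, the target is (1R,5S,6R,7R), with the 3,5-dihydroxyphenyl group at C6 endo (syn to the C2–C3=C4 bridge), the 4-hydroxyphenyl group at C7 exo, and the two aryl groups trans.

The carbene precatalyst enantiomer that gives the (3S,4S) series is assigned by a test reaction.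

**Step 1**
Reactants: 1 3,5-dimethoxybenzaldehyde; 2 (triphenylphosphoranylidene)acetaldehyde
Product: 3 (2E)-3-(3,5-dimethoxyphenyl)prop-2-enal
Conditions: toluene, 80 °C
Reagents that add atoms: none
Why: Wittig olefination with a formyl-stabilised ylide gives the E-enal; no stereocentre is formed.

**Step 2**
Reactants: 3 (2E)-3-(3,5-dimethoxyphenyl)prop-2-enal; 4 (3E)-4-(4-methoxyphenyl)but-3-en-2-one
Product: 5 methyl (3S,4S)-3-(3,5-dimethoxyphenyl)-4-(4-methoxyphenyl)-6-oxoheptanoate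
Conditions: cis-2-(2,4,6-trimethylphenyl)-5a,10b-dihydro-4H,6H-indeno[2,1-b]imidazo[1,5-d][1,4]oxazin-2-ium chloride (C22H23ClN2O, 10 mol%, the antipode that furnishes (3S,4S)-5), 1,8-diazabicyclo[5.4.0]undec-7-ene (20 mol%), CH3OH (10 equiv), THF, 23 °C, slow addition of 3 to 4 (2 equiv)
Reagents that add atoms: methanol, CO
Why: N-heterocyclic-carbene homoenolate Michael addition of the Breslow intermediate of 3 to the β-carbon of 4, then methanolysis of the acyl azolium; the chiral imidazolylidene blocks one face of the homoenolate, and the direct open Michael pathway typical of imidazolylidenes should give the like (3S,4S) pair, which is the diastereomer that closes to a trans-3,4-diarylcyclopentanone.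

**Step 3**
Reactants: 5 methyl (3S,4S)-3-(3,5-dimethoxyphenyl)-4-(4-methoxyphenyl)-6-oxoheptanoate; 6 (2E)-3-(4-methoxyphenyl)prop-2-enoyl chloride
Product: 7 methyl (3S,4S,9E)-3-(3,5-dimethoxyphenyl)-4,10-bis(4-methoxyphenyl)-6,8-dioxodec-9-enoate
Conditions: LiN(SiMe3)2 (2.2 equiv), toluene, 0 °C; then 6 (1.05 equiv), 0 → 23 °C; aq NH4Cl
Reagents that add atoms: none
Why: Claisen-type C-acylation of the kinetic lithium enolate at the unhindered CH3 rather than the β-branched CH2 (the second equivalent of base takes up the acidic β-diketone proton, and the silylamide does not deprotonate the ester α-CH2); no stereocentre is touched.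

**Step 4**
Reactants: 7 methyl (3S,4S,9E)-3-(3,5-dimethoxyphenyl)-4,10-bis(4-methoxyphenyl)-6,8-dioxodec-9-enoate
Product: 10 (1R,5S,6R,7R)-6-(3,5-dimethoxyphenyl)-7-(4-methoxyphenyl)-4-[(E)-2-(4-methoxyphenyl)ethenyl]bicyclo[3.2.1]oct-3-ene-2,8-dione, via triketone 8 (not isolated), via aldol adduct 9 (not isolated)
Conditions: LiN(iPr)2 (2.3 equiv), THF (0.02 M), −78 → 0 °C; CH3CO2H (2.5 equiv), 4 Å molecular sieves, 45 °C; then CH3CO2H (20 equiv), 45 °C
Reagents that add atoms: none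
Why: Proposed new method: the β-diketone dianion of 7 (Harris/Weiler type, γ-carbanion at C1, the only γ-site) acylates itself on the methyl ester in a 5-exo-trig Dieckmann-type closure to triketone 8, whose C1 side chain settles trans to the neighbouring 4-methoxyphenyl group; after buffering to the diisopropylamine/diisopropylammonium acetate pair, the C1-protonated triketone closes by a polyketide-type intramolecular aldol from the C5 enol onto the cinnamoyl ketone C4, and because the bridge can only form on the face that carries the C1 chain (the face of the 3,5-dimethoxyphenyl group), C1 and C5 are set with that aryl endo and the other exo; dehydration of 9 can only go towards C3 because C5 is a bridgehead; closest known chemistry is γ-acylation of β-diketone dianions, base-buffered aldol cyclisation of 3,5,7-triketones and bridged Robinson-type aldol condensations.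

**Step 5**
Reactants: 10 (1R,5S,6R,7R)-6-(3,5-dimethoxyphenyl)-7-(4-methoxyphenyl)-4-[(E)-2-(4-methoxyphenyl)ethenyl]bicyclo[3.2.1]oct-3-ene-2,8-dione
Product: 11 (1R,5S,6R,7R)-6-(3,5-dihydroxyphenyl)-7-(4-hydroxyphenyl)-4-[(E)-2-(4-hydroxyphenyl)ethenyl]bicyclo[3.2.1]oct-3-ene-2,8-dione
Conditions: BBr3 (10 equiv), CH2Cl2, −78 → 0 °C; then H2O, 0 °C
Reagents that add atoms: none
Why: Lewis-acid cleavage of the four aryl methyl ethers (BBr3 demethylation); the bridgeheads C1 and C5 cannot enolise and C6/C7 are not acidic, so no stereocentre is at risk.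

**Compound list**

1 | 3,5-dimethoxybenzaldehyde | COc1cc(C=O)cc(OC)c1 | starting material
2 | (triphenylphosphoranylidene)acetaldehyde | O=CC=P(c1ccccc1)(c1ccccc1)c1ccccc1 | starting material
3 | (2E)-3-(3,5-dimethoxyphenyl)prop-2-enal | COc1cc(/C=C/C=O)cc(OC)c1 | intermediate
4 | (3E)-4-(4-methoxyphenyl)but-3-en-2-one | CC(=O)/C=C/c1ccc(OC)cc1 | starting material
5 | methyl (3S,4S)-3-(3,5-dimethoxyphenyl)-4-(4-methoxyphenyl)-6-oxoheptanoate | COC(=O)C[C@H](c1cc(OC)cc(OC)c1)[C@@H](c1ccc(OC)cc1)CC(C)=O | intermediate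
6 | (2E)-3-(4-methoxyphenyl)prop-2-enoyl chloride | COc1ccc(/C=C/C(Cl)=O)cc1 | starting material
7 | methyl (3S,4S,9E)-3-(3,5-dimethoxyphenyl)-4,10-bis(4-methoxyphenyl)-6,8-dioxodec-9-enoate | COC(=O)C[C@H](c1cc(OC)cc(OC)c1)[C@@H](c1ccc(OC)cc1)CC(=O)CC(=O)/C=C/c1ccc(OC)cc1 | intermediate
8 | (2S,3R,4S)-4-(3,5-dimethoxyphenyl)-3-(4-methoxyphenyl)-2-[(4E)-5-(4-methoxyphenyl)-3-oxopent-4-enoyl]cyclopentan-1-one (C2 epimerisable, acyl chain trans to the 3-aryl group) | O=C(CC(=O)/C=C/c1ccc(OC)cc1)[C@@H]1C(=O)C[C@H](c2cc(OC)cc(OC)c2)[C@H]1c1ccc(OC)cc1 | intermediate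
9 | (1R,5S,6R,7R)-6-(3,5-dimethoxyphenyl)-4-hydroxy-7-(4-methoxyphenyl)-4-[(E)-2-(4-methoxyphenyl)ethenyl]bicyclo[3.2.1]octane-2,8-dione (C4 configuration not defined, lost on dehydration) | O=C1CC(O)(/C=C/c2ccc(OC)cc2)[C@H]2C(=O)[C@@H]1[C@H](c1ccc(OC)cc1)[C@H]2c1cc(OC)cc(OC)c1 | intermediate
10 | (1R,5S,6R,7R)-6-(3,5-dimethoxyphenyl)-7-(4-methoxyphenyl)-4-[(E)-2-(4-methoxyphenyl)ethenyl]bicyclo[3.2.1]oct-3-ene-2,8-dione | O=C1C=C(/C=C/c2ccc(OC)cc2)[C@H]2C(=O)[C@@H]1[C@H](c1ccc(OC)cc1)[C@H]2c1cc(OC)cc(OC)c1 | intermediate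
11 | (1R,5S,6R,7R)-6-(3,5-dihydroxyphenyl)-7-(4-hydroxyphenyl)-4-[(E)-2-(4-hydroxyphenyl)ethenyl]bicyclo[3.2.1]oct-3-ene-2,8-dione | O=C1C=C(/C=C/c2ccc(O)cc2)[C@H]2C(=O)[C@@H]1[C@H](c1ccc(O)cc1)[C@H]2c1cc(O)cc(O)c1 | target

**Step count and risks**

Total steps: 5. Longest linear sequence: 5 (1 → 3 → 5 → 7 → 10 → 11).

The three steps most likely to fail are step 4, step 2 and step 5.

Step 4 carries the most risk. The second deprotonation of 7 may go to the ester α-carbon instead of C1. The aldol from the C5 enol must compete with O-cyclisation of 8 to a 4-pyranone. The facial outcome (3,5-dimethoxyphenyl endo) rests on a modest kinetic preference, not a strong one. The fallback reverses the order of chain extension and first ring closure; it sets out from 5 and comes back to the route at 8. Sodium methoxide in methanol closes 5 in the classical 6-oxoheptanoate Dieckmann-type manner to (2R,3R,4S)-2-acetyl-4-(3,5-dimethoxyphenyl)-3-(4-methoxyphenyl)cyclopentan-1-one F6. The disodium dianion of F6 (NaH, 1,2-dimethoxyethane, reflux) is then cinnamoylated at the acetyl methyl group with commercial methyl (2E)-3-(4-methoxyphenyl)prop-2-enoate to give 8. Here 8 is isolated and closed to 10 in a separate, individually optimised buffered aldol and dehydration.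

Step 2 may give the unlike diastereomer (the one that would close to a cis-diaryl ring), low enantioselectivity, enal self-annulation or simple β-protonation. The fallback replaces carbene catalysis by a sparteine-controlled lithiated allylamine as the chiral homoenolate equivalent; it sets out from 3 and comes back at 5. Reductive amination of 3 with 4-methoxyaniline and NaBH(OAc)3 gives N-[(2E)-3-(3,5-dimethoxyphenyl)prop-2-en-1-yl]-4-methoxyaniline F1. Di-tert-butyl dicarbonate converts it into tert-butyl N-[(2E)-3-(3,5-dimethoxyphenyl)prop-2-en-1-yl]-N-(4-methoxyphenyl)carbamate F2. Lithiation with n-BuLi and sparteine (of the handedness that delivers the (3R,4S) adduct) in toluene at −78 °C and conjugate addition to 4 gives the enecarbamate tert-butyl N-[(1Z,3R,4S)-3-(3,5-dimethoxyphenyl)-4-(4-methoxyphenyl)-6-oxohept-1-en-1-yl]-N-(4-methoxyphenyl)carbamate F3. Dilute aqueous HCl hydrolyses it to (3S,4S)-3-(3,5-dimethoxyphenyl)-4-(4-methoxyphenyl)-6-oxoheptanal F4. Oxidation with NaClO2 gives (3S,4S)-3-(3,5-dimethoxyphenyl)-4-(4-methoxyphenyl)-6-oxoheptanoic acid F5, and trimethylsilyldiazomethane in methanol esterifies it to 5.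

Step 5 exposes a non-enolisable bridged β-diketone, a dienone and an endo electron-rich arene to a strong Lewis acid; Friedel–Crafts closure onto the enone or ring cleavage on work-up could compete. The fallback moves the demethylation to the robust acyclic stage and finishes with fluoride-labile groups; it sets out from 7 and comes back at 11. BBr3 (CH2Cl2, −78 → −10 °C, the aryl ethers going before the aliphatic ester) gives methyl (3S,4S,9E)-3-(3,5-dihydroxyphenyl)-4,10-bis(4-hydroxyphenyl)-6,8-dioxodec-9-enoate F7. tert-Butyldimethylsilyl chloride and imidazole give the tetrakis(silyl ether) methyl (3S,4S,9E)-3-[3,5-bis(tert-butyldimethylsilyloxy)phenyl]-4,10-bis[4-(tert-butyldimethylsilyloxy)phenyl]-6,8-dioxodec-9-enoate F8. The conditions of step 4 then take F8 through the silylated triketone (2S,3R,4S)-4-[3,5-bis(tert-butyldimethylsilyloxy)phenyl]-3-[4-(tert-butyldimethylsilyloxy)phenyl]-2-{(4E)-5-[4-(tert-butyldimethylsilyloxy)phenyl]-3-oxopent-4-enoyl}cyclopentan-1-one F9 and the silylated aldol adduct (1R,5S,6R,7R)-6-[3,5-bis(tert-butyldimethylsilyloxy)phenyl]-4-hydroxy-7-[4-(tert-butyldimethylsilyloxy)phenyl]-4-{(E)-2-[4-(tert-butyldimethylsilyloxy)phenyl]ethenyl}bicyclo[3.2.1]octane-2,8-dione F10, neither isolated, to the tetra-O-(tert-butyldimethylsilyl) derivative F11 of the target. HF·pyridine in THF at 0 °C releases 11.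

**Further compounds**

F1 | step 2 | N-[(2E)-3-(3,5-dimethoxyphenyl)prop-2-en-1-yl]-4-methoxyaniline | COc1ccc(NC/C=C/c2cc(OC)cc(OC)c2)cc1
F2 | step 2 | tert-butyl N-[(2E)-3-(3,5-dimethoxyphenyl)prop-2-en-1-yl]-N-(4-methoxyphenyl)carbamate | COc1ccc(N(C/C=C/c2cc(OC)cc(OC)c2)C(=O)OC(C)(C)C)cc1
F3 | step 2 | tert-butyl N-[(1Z,3R,4S)-3-(3,5-dimethoxyphenyl)-4-(4-methoxyphenyl)-6-oxohept-1-en-1-yl]-N-(4-methoxyphenyl)carbamate | CC(C)(C)OC(=O)N(c1ccc(OC)cc1)/C=C\[C@H](c1cc(OC)cc(OC)c1)[C@@H](c1ccc(OC)cc1)CC(C)=O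
F4 | step 2 | (3S,4S)-3-(3,5-dimethoxyphenyl)-4-(4-methoxyphenyl)-6-oxoheptanal | O=CC[C@H](c1cc(OC)cc(OC)c1)[C@@H](c1ccc(OC)cc1)CC(C)=O
F5 | step 2 | (3S,4S)-3-(3,5-dimethoxyphenyl)-4-(4-methoxyphenyl)-6-oxoheptanoic acid | OC(=O)C[C@H](c1cc(OC)cc(OC)c1)[C@@H](c1ccc(OC)cc1)CC(C)=O
F6 | step 4 | (2R,3R,4S)-2-acetyl-4-(3,5-dimethoxyphenyl)-3-(4-methoxyphenyl)cyclopentan-1-one | CC(=O)[C@@H]1C(=O)C[C@H](c2cc(OC)cc(OC)c2)[C@H]1c1ccc(OC)cc1
F7 | step 5 | methyl (3S,4S,9E)-3-(3,5-dihydroxyphenyl)-4,10-bis(4-hydroxyphenyl)-6,8-dioxodec-9-enoate | COC(=O)C[C@H](c1cc(O)cc(O)c1)[C@@H](c1ccc(O)cc1)CC(=O)CC(=O)/C=C/c1ccc(O)cc1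
F8 | step 5 | methyl (3S,4S,9E)-3-[3,5-bis(tert-butyldimethylsilyloxy)phenyl]-4,10-bis[4-(tert-butyldimethylsilyloxy)phenyl]-6,8-dioxodec-9-enoate | COC(=O)C[C@H](c1cc(O[Si](C)(C)C(C)(C)C)cc(O[Si](C)(C)C(C)(C)C)c1)[C@@H](c1ccc(O[Si](C)(C)C(C)(C)C)cc1)CC(=O)CC(=O)/C=C/c1ccc(O[Si](C)(C)C(C)(C)C)cc1
F9 | step 5 | (2S,3R,4S)-4-[3,5-bis(tert-butyldimethylsilyloxy)phenyl]-3-[4-(tert-butyldimethylsilyloxy)phenyl]-2-{(4E)-5-[4-(tert-butyldimethylsilyloxy)phenyl]-3-oxopent-4-enoyl}cyclopentan-1-one | O=C(CC(=O)/C=C/c1ccc(O[Si](C)(C)C(C)(C)C)cc1)[C@@H]1C(=O)C[C@H](c2cc(O[Si](C)(C)C(C)(C)C)cc(O[Si](C)(C)C(C)(C)C)c2)[C@H]1c1ccc(O[Si](C)(C)C(C)(C)C)cc1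
F10 | step 5 | (1R,5S,6R,7R)-6-[3,5-bis(tert-butyldimethylsilyloxy)phenyl]-4-hydroxy-7-[4-(tert-butyldimethylsilyloxy)phenyl]-4-{(E)-2-[4-(tert-butyldimethylsilyloxy)phenyl]ethenyl}bicyclo[3.2.1]octane-2,8-dione | O=C1CC(O)(/C=C/c2ccc(O[Si](C)(C)C(C)(C)C)cc2)[C@H]2C(=O)[C@@H]1[C@H](c1ccc(O[Si](C)(C)C(C)(C)C)cc1)[C@H]2c1cc(O[Si](C)(C)C(C)(C)C)cc(O[Si](C)(C)C(C)(C)C)c1
F11 | step 5 | (1R,5S,6R,7R)-6-[3,5-bis(tert-butyldimethylsilyloxy)phenyl]-7-[4-(tert-butyldimethylsilyloxy)phenyl]-4-{(E)-2-[4-(tert-butyldimethylsilyloxy)phenyl]ethenyl}bicyclo[3.2.1]oct-3-ene-2,8-dione | O=C1C=C(/C=C/c2ccc(O[Si](C)(C)C(C)(C)C)cc2)[C@H]2C(=O)[C@@H]1[C@H](c1ccc(O[Si](C)(C)C(C)(C)C)cc1)[C@H]2c1cc(O[Si](C)(C)C(C)(C)C)cc(O[Si](C)(C)C(C)(C)C)c1
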